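Amounts first: each mole of J you charge, the limiting reagent, has to stand somewhere at any moment, so keep a ledger per mole charged.

| flask | J | remark | time |
|---|---|---|---|
| blue | 0.042 M | run made earlier |  |
| amber | 0.13 M | run made earlier |  |
| larch | 0.015 M |  | 5.0 h |
| oak | 0.030 M |  | 5.0 h |
| ash | 0.060 M |  | 5.0 h |
| alder | 0.12 M |  | 5.0 h |

- blue (time / h: L / %): 0.200: 1.4; 0.667: 7.9; 1.33: 17.9; 2.00: 25.6; 2.50: 30.4
- amber (time / h: L / %): 0.200: 1.0; 0.667: 7.2; 1.33: 18.3; 2.00: 26.2; 2.50: 29.3

(scatter of a reading: 0.5 percentage points)

- [L] at the end for larch, oak, ash, alder, in this order
- the shape of the row from first to last (rises all the way / hardly changes / falls all the way / falls, then rises / rises, then falls)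

- "hardly changes" means that all values lie within two and a half points (for a concentration: within two and a half percent of the largest)

Open the ledger at 2.50 h, the last reading. The blue run has 30.4% of its J standing as L and the amber run has 29.3%, although amber holds 3.10 times the charge of blue. The gap of 1.1 percentage points stands beside a scatter of 0.5 points on each reading, and it changes sign along the runs: at 1.33 h amber stands higher than blue, at 18.3% against 17.9%.

So follow one molecule of J. Across these two charges, its prospects do not visibly depend on how many others share the flask. Call the mean of the two readings the chance, 29.8%, meaning the share of charged J that stands as L at a given moment. The amount of L is then the chance times the charge. The other entry, 70.2%, is unread: it may be J still unreacted, or something else that J has become.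

The end of the books needs a guess, because the mean gain of L is 7.8 points from 1.33 h to 2.00 h, then 3.9 points from there to 2.50 h. My own reckoning carries the chance unchanged to 5.0 h, which gives 0.00448 M for larch and 0.0358 M for alder, a row that rises with the charge.

The forecast is higher, at 0.0054 M, 0.0108 M, 0.0216 M and 0.0432 M, a chance of 36.0%. It agrees on the form, “proportional to the charge”, and its row rises all the way.

Larch, oak, ash and alder end at 0.00460 M, 0.00919 M, 0.0184 M and 0.0368 M, and the row rises all the way.

    J → E (k = 2.30 × 10⁻⁴ s⁻¹)
    E ⇌ Z (K = 8.70, k = 1.50 × 10⁻⁴ s⁻¹)
    E ⇌ D (K = 0.510, k = 0.00130 s⁻¹)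
    E ⇌ L (K = 1.80, k = 2.70 × 10⁻⁴ s⁻¹)

Of the larch charge, 30.6% stands as L at 5.00 h, where the forecast held 36.0%. The step between E and L has a relaxation half-life, both ways together, of 0.458 h, short against the 5.0 h. Multiply the chance of 29.8% by the larch charge and you get 0.00448 M against 0.00460 M; by the alder charge, 0.0358 M against 0.0368 M.

The earlier runs and the new flask are simulated with constants of no real substance; the scatter is artificial.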